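**Retrosynthetic overview**

1. The target is ring A (a hexasubstituted acylresorcinol) joined through one CH2 to ring B (a 2-butanoyl-4,4-dimethylcyclohexane-1,3,5-trione, drawn as its dienol). The last disconnections are the two O-benzyl groups and then the C-butanoyl group of ring B.
2. Ring B, as its dienone bis-enol ether 20, is cut at C1–C2 and C3–C4 into cyclobutenone 16 (which supplies C1, C4, C5 and the C(CH3)2 carbon C6) and the two alkyne carbons of ynol ether 12. Compound 12 already carries ring A on the bridging CH2, so ring B arises from the four-membered ring of 16 by insertion of two carbons.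
3. Enabling feature: ring B has oxygen on C1, C3 and C5 and a quaternary C(CH3)2 carbon between two oxygenated carbons, so it is a 6,6-dimethylcyclohexa-2,4-dienone that cannot aromatise. This is what 6π closure of a dienylketene gives: the ketene C=O becomes C1=O, the ynol ether oxygen sits on C3, the alkoxy group of the cyclobutenone on C5, and the bridge-bearing C2 is the nucleophilic ynol ether carbon.
4. Ynol ether 12 comes from benzylic chloride 5 by Negishi coupling with a methoxyethynylzinc reagent; 5 comes from 2,5-dimethylresorcinol by acylation, benzylation and chloromethylation. Cyclobutenone 16 comes from dimethylketene and ethoxyacetylene.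
5. Ring order: ring A is bought; the four-membered ring is made in step 6 and enlarged to ring B in step 7.

Key step: step 7

Assumption: the target is one enol tautomer of a 2-acylcyclohexane-1,3,5-trione whose tautomers interconvert freely, and it has no stereocentre, so no stereocontrol is needed.

**Step 1**
Reactants: 1 2,5-dimethylbenzene-1,3-diol; 2 butanoyl chloride
Product: 3 1-(2,4-dihydroxy-3,6-dimethylphenyl)butan-1-one
Conditions: AlCl3 (2.5 equiv), PhNO2, 0 → 40 °C; then 1 M HCl
Reagents that add atoms: none
Why: Friedel–Crafts acylation at C4 (equivalent to C6), which is ortho and para to the two hydroxyl groups, and the chelated ketone formed should be deactivated against a second acylation.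

**Step 2**
Reactants: 3 1-(2,4-dihydroxy-3,6-dimethylphenyl)butan-1-one
Product: 4 1-[2,4-bis(benzyloxy)-3,6-dimethylphenyl]butan-1-one
Conditions: BnBr (2.5 equiv), K2CO3, DMF, 70 °C
Reagents that add atoms: benzyl bromide, BrCc1ccccc1
Why: Williamson ether synthesis, in which DMF and heat should overcome the hydrogen bond of the phenol ortho to the ketone.

**Step 3**
Reactants: 4 1-[2,4-bis(benzyloxy)-3,6-dimethylphenyl]butan-1-one
Product: 5 1-[2,4-bis(benzyloxy)-5-(chloromethyl)-3,6-dimethylphenyl]butan-1-one
Conditions: (CH2O)n, HCl (g), 1,4-dioxane, 50 °C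
Reagents that add atoms: formaldehyde (as paraformaldehyde), C=O; hydrogen chloride, Cl
Why: Blanc chloromethylation at the only free ring position, which is ortho and para to the two benzyloxy groups, while the crowded fully substituted product should resist diarylmethane formation.

**Step 4**
Reactants: 6 trichloroethene
Product: 8 (E)-1,2-dichloro-1-methoxyethene, via dichloroethyne 7 (not isolated)
Conditions: NaOMe, MeOH, reflux; distillation
Reagents that add atoms: sodium methoxide, [Na+].[O-]C
Why: base-induced dehydrochlorination to the chloroalkyne followed by anti addition of methanol is the standard entry to 1,2-dichlorovinyl ethers.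

**Step 5**
Reactants: 8 (E)-1,2-dichloro-1-methoxyethene; 5 1-[2,4-bis(benzyloxy)-5-(chloromethyl)-3,6-dimethylphenyl]butan-1-one
Product: 12 1-[2,4-bis(benzyloxy)-5-(3-methoxyprop-2-yn-1-yl)-3,6-dimethylphenyl]butan-1-one, via 1-chloro-2-methoxyethyne 9 (not isolated), via lithium methoxyacetylide 10 (not isolated), via chloro(methoxyethynyl)zinc 11 (not isolated)
Conditions: 8 (1.5 equiv), n-BuLi (2 equiv per 8), THF, −78 → −40 °C; ZnCl2, −40 → 0 °C; then 5, PdCl2(DPEphos) (5 mol %; DPEphos = bis[2-(diphenylphosphino)phenyl] ether), 23 → 50 °C; pH 7 buffer work-up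
Reagents that add atoms: none
Why: elimination and chlorine–lithium exchange give the lithium alkoxyacetylide, and after transmetalation to zinc a Negishi benzyl–alkynyl coupling should join it to 5 without attack on or enolisation of the hindered aryl ketone.

**Step 6**
Reactants: 13 2-methylpropanoyl chloride; 14 ethoxyethyne
Product: 16 3-ethoxy-4,4-dimethylcyclobut-2-en-1-one, via dimethylketene 15 (not isolated)
Conditions: Et3N, Et2O, 0 °C → reflux
Reagents that add atoms: none
Why: dehydrochlorination gives the ketene, which should undergo a regioselective [2+2] cycloaddition with the ynol ether (ketene carbonyl carbon to the unsubstituted alkyne carbon).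

**Step 7**
Reactants: 16 3-ethoxy-4,4-dimethylcyclobut-2-en-1-one; 12 1-[2,4-bis(benzyloxy)-5-(3-methoxyprop-2-yn-1-yl)-3,6-dimethylphenyl]butan-1-one
Product: 20 2-{[2,4-bis(benzyloxy)-5-butanoyl-3,6-dimethylphenyl]methyl}-5-ethoxy-3-methoxy-6,6-dimethylcyclohexa-2,4-dien-1-one, via vinylketene 17 (not isolated), via 4-alkenylcyclobutenone 18 (not isolated), via dienylketene 19 (not isolated)
Conditions: 16 (2 equiv), toluene, 150 °C, sealed tube, argon, dark
Reagents that add atoms: none
Why: Proposed new method: thermal 4π-electrocyclic opening of the C1–C4 bond of 16 should give vinylketene 17, whose ketene C=C adds ynol ether 12 in a [2+2] cycloaddition (ketene carbon to the alkyne carbon bearing the benzylic CH2) to give 18; a second 4π opening gives dienylketene 19, which closes the six-membered ring by 6π-disrotatory electrocyclisation between the ketene carbon and the C(CH3)2 terminus, so the four-membered ring of 16 is enlarged by the two alkyne carbons. The closest known reaction type is the Danheiser benzannulation of cyclobutenones with alkoxy- and siloxyalkynes, and the last event is the thermal closure of dienylketenes to cyclohexa-2,4-dienones known from Barton–Quinkert chemistry; what is new is a 4,4-dimethyl-3-alkoxycyclobutenone, whose quaternary terminus makes the cascade stop at the dienone instead of a phenol. No stereocentre survives, since the one in racemic 18 becomes sp2. The step needs regioselectivity in the [2+2], which the polarisation of the ynol ether should secure, and the 3E geometry of 19 (ketene carbon cis to C5), which should be reached because the opening of 18 is reversible and only this isomer is drained by the 6π closure. A methyl ynol ether is used because it has no β-hydrogen for retro-ene loss at 150 °C, and the benzyl ethers keep phenols from adding to the ketenes.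

**Step 8**
Reactants: 20 2-{[2,4-bis(benzyloxy)-5-butanoyl-3,6-dimethylphenyl]methyl}-5-ethoxy-3-methoxy-6,6-dimethylcyclohexa-2,4-dien-1-one
Product: 21 2-{[2,4-bis(benzyloxy)-5-butanoyl-3,6-dimethylphenyl]methyl}-3,5-dihydroxy-4,4-dimethylcyclohexa-2,5-dien-1-one
Conditions: 3 M HCl, THF, 60 °C
Reagents that add atoms: water, O
Why: acid hydrolysis of the two vinylogous esters (conjugate addition of water and loss of alcohol) should give the enolised trione, while the benzyl ethers and the aryl ketone are stable to dilute acid.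

**Step 9**
Reactants: 21 2-{[2,4-bis(benzyloxy)-5-butanoyl-3,6-dimethylphenyl]methyl}-3,5-dihydroxy-4,4-dimethylcyclohexa-2,5-dien-1-one; 22 butanoic acid
Product: 23 2-{[2,4-bis(benzyloxy)-5-butanoyl-3,6-dimethylphenyl]methyl}-6-butanoyl-3,5-dihydroxy-4,4-dimethylcyclohexa-2,5-dien-1-one
Conditions: DCC, DMAP, CH2Cl2, 0 °C → rt
Reagents that add atoms: none
Why: carbodiimide activation and DMAP-mediated C-acylation of a cyclic 1,3-dicarbonyl should place the butanoyl group on the only free ring carbon, because any O-acyl isomer is returned by DMAP and the chelated 2-acyl trione is the thermodynamic sink.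

**Step 10**
Reactants: 23 2-{[2,4-bis(benzyloxy)-5-butanoyl-3,6-dimethylphenyl]methyl}-6-butanoyl-3,5-dihydroxy-4,4-dimethylcyclohexa-2,5-dien-1-one
Product: 24 2-butanoyl-6-[(3-butanoyl-4,6-dihydroxy-2,5-dimethylphenyl)methyl]-3,5-dihydroxy-4,4-dimethylcyclohexa-2,5-dien-1-one
Conditions: H2 (1 atm), 10% Pd/C, EtOAc, rt
Reagents that add atoms: none
Why: hydrogenolysis of the two aryl benzyl ethers under neutral conditions should leave the enolised triketone, the methylene bridge and the hindered aryl ketone untouched.

**Compound list**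

1 | 2,5-dimethylbenzene-1,3-diol | Cc1cc(O)c(C)c(O)c1 | starting material
2 | butanoyl chloride | CCCC(=O)Cl | starting material
3 | 1-(2,4-dihydroxy-3,6-dimethylphenyl)butan-1-one | CCCC(=O)c1c(O)c(C)c(O)cc1C | intermediate
4 | 1-[2,4-bis(benzyloxy)-3,6-dimethylphenyl]butan-1-one | CCCC(=O)c1c(OCc2ccccc2)c(C)c(OCc3ccccc3)cc1C | intermediate
5 | 1-[2,4-bis(benzyloxy)-5-(chloromethyl)-3,6-dimethylphenyl]butan-1-one | CCCC(=O)c1c(OCc2ccccc2)c(C)c(OCc3ccccc3)c(CCl)c1C | intermediate
6 | trichloroethene | ClC=C(Cl)Cl | starting material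
7 | dichloroethyne | ClC#CCl | intermediate
8 | (E)-1,2-dichloro-1-methoxyethene | Cl/C=C(/Cl)OC | intermediate
9 | 1-chloro-2-methoxyethyne | ClC#COC | intermediate
10 | lithium methoxyacetylide | [Li]C#COC | intermediate
11 | chloro(methoxyethynyl)zinc | Cl[Zn]C#COC | intermediate
12 | 1-[2,4-bis(benzyloxy)-5-(3-methoxyprop-2-yn-1-yl)-3,6-dimethylphenyl]butan-1-one | CCCC(=O)c1c(OCc2ccccc2)c(C)c(OCc3ccccc3)c(CC#COC)c1C | intermediate
13 | 2-methylpropanoyl chloride | CC(C)C(=O)Cl | starting material
14 | ethoxyethyne | C#COCC | starting material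
15 | dimethylketene (2-methylprop-1-en-1-one) | CC(C)=C=O | intermediate
16 | 3-ethoxy-4,4-dimethylcyclobut-2-en-1-one | CCOC1=CC(=O)C1(C)C | intermediate
17 | 3-ethoxy-4-methylpenta-1,3-dien-1-one (vinylketene) | O=C=CC(OCC)=C(C)C | intermediate
18 | 2-{[2,4-bis(benzyloxy)-5-butanoyl-3,6-dimethylphenyl]methyl}-4-(1-ethoxy-2-methylprop-1-en-1-yl)-3-methoxycyclobut-2-en-1-one (racemic) | CCCC(=O)c1c(OCc2ccccc2)c(C)c(OCc3ccccc3)c(CC4=C(OC)C(C(OCC)=C(C)C)C4=O)c1C | intermediate
19 | (3E)-2-{[2,4-bis(benzyloxy)-5-butanoyl-3,6-dimethylphenyl]methyl}-5-ethoxy-3-methoxy-6-methylhepta-1,3,5-trien-1-one (dienylketene) | CCCC(=O)c1c(OCc2ccccc2)c(C)c(OCc3ccccc3)c(CC(=C=O)/C(OC)=C\C(OCC)=C(C)C)c1C | intermediate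
20 | 2-{[2,4-bis(benzyloxy)-5-butanoyl-3,6-dimethylphenyl]methyl}-5-ethoxy-3-methoxy-6,6-dimethylcyclohexa-2,4-dien-1-one | CCCC(=O)c1c(OCc2ccccc2)c(C)c(OCc3ccccc3)c(CC4=C(OC)C=C(OCC)C(C)(C)C4=O)c1C | intermediate
21 | 2-{[2,4-bis(benzyloxy)-5-butanoyl-3,6-dimethylphenyl]methyl}-3,5-dihydroxy-4,4-dimethylcyclohexa-2,5-dien-1-one | CCCC(=O)c1c(OCc2ccccc2)c(C)c(OCc3ccccc3)c(CC4=C(O)C(C)(C)C(O)=CC4=O)c1C | intermediate
22 | butanoic acid | CCCC(=O)O | starting material
23 | 2-{[2,4-bis(benzyloxy)-5-butanoyl-3,6-dimethylphenyl]methyl}-6-butanoyl-3,5-dihydroxy-4,4-dimethylcyclohexa-2,5-dien-1-one | CCCC(=O)C1=C(O)C(C)(C)C(O)=C(Cc2c(C)c(C(=O)CCC)c(OCc3ccccc3)c(C)c2OCc4ccccc4)C1=O | intermediate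
24 | 2-butanoyl-6-[(3-butanoyl-4,6-dihydroxy-2,5-dimethylphenyl)methyl]-3,5-dihydroxy-4,4-dimethylcyclohexa-2,5-dien-1-one | CCCC(=O)C1=C(O)C(C)(C)C(O)=C(Cc2c(C)c(C(=O)CCC)c(O)c(C)c2O)C1=O | target

**Step count and risks**

Total step count: 10. Longest linear sequence: 8 steps (steps 1, 2, 3, 5, 7, 8, 9, 10).

Steps most likely to fail:

Step 7 (proposed new method). The opening of the 3-alkoxy-4,4-dimethylcyclobutenone may need a temperature at which the vinylketene is lost before the ynol ether captures it, by reclosure, dimerisation or a 1,5-hydrogen shift from a methyl group. The closure may also stall at the 4-alkenylcyclobutenone stage. The fallback uses known chemistry; it sets out from 5 and comes back at 23. Commercial 1-(2,4,6-trihydroxyphenyl)butan-1-one would be methylated twice at one ring carbon (MeI, NaOMe, MeOH, 0 °C to rt; dearomatising C,C-dialkylation of an acylphloroglucinol) to give 2-butanoyl-3,5-dihydroxy-4,4-dimethylcyclohexa-2,5-dien-1-one F1. The sodium enolate of F1 would then be C-alkylated at its only free ring carbon by benzylic chloride 5 (NaOMe, MeOH–THF, 0 °C to rt) to give 23, which enters step 10. Ring B is then bought as an aromatic ring and dearomatised, and steps 4 to 9 fall away.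

Step 5. Oxidative addition and transmetalation at the doubly ortho-substituted benzylic chloride may be slow, so that homocoupling of the benzylic partner or decomposition of the acid-sensitive ynol ether during isolation takes over. The fallback sets out from 5 (with 8 as the source of the acetylide) and comes back at 12. The ketone of 5 would be masked as a silyl enol ether (KN(SiMe3)2, TBSCl, THF, −78 °C) to give (Z)-1-[2,4-bis(benzyloxy)-5-(chloromethyl)-3,6-dimethylphenyl]-1-(tert-butyldimethylsilyloxy)but-1-ene F2. Uncatalysed SN2 displacement of the benzylic chloride by lithium methoxyacetylide 10 (from 8 and n-BuLi; THF–DMPU, NaI cat., −78 to 0 °C) would give (Z)-1-[2,4-bis(benzyloxy)-5-(3-methoxyprop-2-yn-1-yl)-3,6-dimethylphenyl]-1-(tert-butyldimethylsilyloxy)but-1-ene F3. Fluoride (Bu4NF, THF, 0 °C) would then release the ketone to give 12.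

Step 3. The very electron-rich benzylic chloride may alkylate a second arene molecule to a diarylmethane, and the benzyl ethers may be partly cleaved by the acid. The fallback sets out from 3 and comes back at 5, replacing steps 2 and 3. Rieche formylation of 3 (Cl2CHOMe, TiCl4, CH2Cl2, 0 °C) at the free ring position would give 5-butanoyl-2,4-dihydroxy-3,6-dimethylbenzaldehyde F4. Benzylation (BnBr, K2CO3, DMF, 70 °C) would give 2,4-bis(benzyloxy)-5-butanoyl-3,6-dimethylbenzaldehyde F5. NaBH4 (MeOH–THF, −20 °C) would reduce the aldehyde beside the hindered ketone to 1-[2,4-bis(benzyloxy)-5-(hydroxymethyl)-3,6-dimethylphenyl]butan-1-one F6, and SOCl2 (CH2Cl2, 0 °C) would convert F6 into 5.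

**Further compounds**

F1 | step 7 | 2-butanoyl-3,5-dihydroxy-4,4-dimethylcyclohexa-2,5-dien-1-one | CCCC(=O)C1=C(O)C(C)(C)C(O)=CC1=O
F2 | step 5 | (Z)-1-[2,4-bis(benzyloxy)-5-(chloromethyl)-3,6-dimethylphenyl]-1-(tert-butyldimethylsilyloxy)but-1-ene | CC/C=C(\O[Si](C)(C)C(C)(C)C)c1c(OCc2ccccc2)c(C)c(OCc3ccccc3)c(CCl)c1C
F3 | step 5 | (Z)-1-[2,4-bis(benzyloxy)-5-(3-methoxyprop-2-yn-1-yl)-3,6-dimethylphenyl]-1-(tert-butyldimethylsilyloxy)but-1-ene | CC/C=C(\O[Si](C)(C)C(C)(C)C)c1c(OCc2ccccc2)c(C)c(OCc3ccccc3)c(CC#COC)c1C
F4 | step 3 | 5-butanoyl-2,4-dihydroxy-3,6-dimethylbenzaldehyde | CCCC(=O)c1c(O)c(C)c(O)c(C=O)c1C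
F5 | step 3 | 2,4-bis(benzyloxy)-5-butanoyl-3,6-dimethylbenzaldehyde | CCCC(=O)c1c(OCc2ccccc2)c(C)c(OCc3ccccc3)c(C=O)c1C
F6 | step 3 | 1-[2,4-bis(benzyloxy)-5-(hydroxymethyl)-3,6-dimethylphenyl]butan-1-one | CCCC(=O)c1c(OCc2ccccc2)c(C)c(OCc3ccccc3)c(CO)c1C
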